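Counting the main chain from the ring OCH2 of the butenolide (C1), past the ring α-carbon (C3), out to the carbinol carbon of the allylic alcohol (C16), the acyclic stereocentres C7 and C11 carry the same CH2OAc group, are bridged by C8–C10 and have the same handedness, so the C6–C12 segment is C2-symmetric; the butenolide ring lies outside it. Everything rests on cutting C6–C7 and C11–C12 together. A double orthoester Claisen rearrangement of (2R,3E,8E,10R)-undeca-3,8-diene-2,10-diol, two (R)-methyl carbinols on E-alkenes joined by three CH2 groups, makes both bonds and both stereocentres at once; in the resulting diester the E-propenyl groups are latent CH2OAc and the ester arms grow into the butenolide and Z-allylic alcohol chains.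

Key step: step 5

Remark: the target is read as (7R,11R) with a Z C14=C15 alkene (chain cis to CH2OH); an (R)-carbinol on an E-alkene maps onto an (R)-centre in the rearranged diester, so (R)-but-3-yn-2-ol is the correct enantiomer of the chiral starting material.

Step 1
Reactants: 1 (R)-but-3-yn-2-ol
Product: 2 (R)-tert-butyl(but-3-yn-2-yloxy)dimethylsilane
Conditions: TBSCl, imidazole, CH2Cl2, 0 °C to rt
Reagents that add atoms: tert-butyldimethylsilyl chloride, CC(C)(C)[Si](C)(C)Cl
Why: Imidazole-promoted O-silylation of a secondary alcohol should mask the hydroxyl before the acetylide chemistry without touching the (R)-centre.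

Step 2
Reactants: 2 (R)-tert-butyl(but-3-yn-2-yloxy)dimethylsilane (2.2 equiv), 3 1,3-dibromopropane
Product: 6 (2R,10R)-2,10-bis{[tert-butyl(dimethyl)silyl]oxy}undeca-3,8-diyne, via lithium acetylide 4 (not isolated), via bromoalkyne 5 (not isolated)
Conditions: n-BuLi (2.15 equiv), THF, −78 °C; then 3 (1.0 equiv), DMPU, −78 °C to rt
Reagents that add atoms: 1,3-dibromopropane (3), BrCCCBr
Why: Deprotonation of the terminal alkyne gives lithium acetylide 4, which should displace both primary bromides of 3 by SN2 in the dipolar cosolvent (acetylide alkylation) by way of bromoalkyne 5; the (R)-carbinol centres are remote from the reacting carbons and are retained, and joining two molecules of one enantiomer channels any minor enantiomer of 1 into a separable meso diastereomer.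

Step 3
Reactants: 6 (2R,10R)-2,10-bis{[tert-butyl(dimethyl)silyl]oxy}undeca-3,8-diyne
Product: 7 (2R,10R)-undeca-3,8-diyne-2,10-diol
Conditions: Bu4NF, THF, 0 °C to rt
Reagents that add atoms: none
Why: Fluoride-induced Si–O cleavage (desilylation) should free both propargylic alcohols, which are needed as directing groups in the next step.

Step 4
Reactants: 7 (2R,10R)-undeca-3,8-diyne-2,10-diol
Product: 9 (2R,3E,8E,10R)-undeca-3,8-diene-2,10-diol, via cyclic alkenylalanate 8 (not isolated)
Conditions: LiAlH4, THF, 0 °C to reflux; then H2O, aq. NaOH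
Reagents that add atoms: none
Why: Each lithium alkoxyaluminium hydride should deliver hydride to the adjacent alkyne in an anti sense (hydroxyl-directed trans-hydroalumination of propargylic alcohols) to give cyclic alkenylalanate 8, and protonolysis on work-up should leave only E-alkenes with both carbinol centres unchanged.

Step 5
Reactants: 9 (2R,3E,8E,10R)-undeca-3,8-diene-2,10-diol, 10 triethyl orthoacetate
Product: 13 diethyl (3R,7R)-3,7-di[(E)-prop-1-en-1-yl]nonanedioate, via bis(orthoester) 11 (not isolated), via bis(ketene acetal) 12 (not isolated)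
Conditions: 10 (excess), EtCO2H (cat.), 140 °C, EtOH distilled off
Reagents that add atoms: triethyl orthoacetate (10), CCOC(C)(OCC)OCC
Why: Acid-catalysed exchange places each hydroxyl on an orthoester carbon (11), loss of ethanol gives bis(ketene acetal) 12, and each allyl ketene acetal undergoes a concerted [3,3]-sigmatropic shift that forms C6–C7 and C11–C12 and turns each carbinol C–O bond into an ester carbonyl. The closest known reaction is the Johnson–Claisen (orthoester Claisen) rearrangement of E-configured secondary allylic alcohols, here run at both ends of one diol. No ring is closed. C7 and C11 are each controlled by the adjacent carbinol centre: in the chair transition state the carbinol methyl is equatorial and bond breaking and bond making occur on the same face of the allyl unit, so each (R)-carbinol becomes an (R)-CH bearing CH2CO2Et, the chain and an E-propenyl group. The step needs chair selectivity and an equatorial methyl at both ends, which the E-alkene geometry and the 1,3-diaxial clash of an axial methyl with the ketene acetal ethoxy group should secure. The two events are independent, so any leak would show up as a separable diastereomer and not as eroded enantiopurity.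

Step 6
Reactants: 13 diethyl (3R,7R)-3,7-di[(E)-prop-1-en-1-yl]nonanedioate
Product: 16 (4R,4'R)-4,4'-(propane-1,3-diyl)bis(dihydrofuran-2(3H)-one), via bis-ozonide 14 (not isolated), via diol diester 15 (not isolated)
Conditions: O3, CH2Cl2, −78 °C; then NaBH4, EtOH, −78 °C to rt; then 1 M HCl, rt
Reagents that add atoms: ozone, [O-][O+]=O
Why: Ozone should cleave both E-propenyl groups through ozonide 14 (Criegee ozonolysis), borohydride should reduce the fragments to the primary alcohols of 15, and each γ-hydroxy ester should close to a five-membered lactone on acidification, while C7 and C11 sit β to the carbonyls and cannot epimerise.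

Step 7
Reactants: 16 (4R,4'R)-4,4'-(propane-1,3-diyl)bis(dihydrofuran-2(3H)-one)
Product: 17 (4R,4'R)-4,4'-(propane-1,3-diyl)bis(tetrahydrofuran-2-ol) (anomer mixture)
Conditions: i-Bu2AlH (2.2 equiv), CH2Cl2, −78 °C; aq. KNaC4H4O6
Reagents that add atoms: none
Why: At −78 °C i-Bu2AlH should add a single hydride to each γ-lactone (partial lactone reduction) and the lactols are released only on aqueous work-up, so over-reduction to the open diol is avoided.

Step 8
Reactants: 17 (4R,4'R)-4,4'-(propane-1,3-diyl)bis(tetrahydrofuran-2-ol)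
Product: 19 (2R,6R)-2,6-di(prop-2-en-1-yl)heptane-1,7-diol, via hydroxy aldehyde 18 (not isolated)
Conditions: Ph3PCH3Br (excess), KOt-Bu, THF, 0 °C to rt
Reagents that add atoms: methyltriphenylphosphonium bromide, C[P+](c1ccccc1)(c1ccccc1)c1ccccc1.[Br-]
Why: Excess ylide deprotonates the lactols, which open to hydroxy aldehyde 18 and undergo Wittig methylenation at both ends, adding C4 and C14 as terminal CH2 groups without affecting the β-stereocentres.

Step 9
Reactants: 19 (2R,6R)-2,6-di(prop-2-en-1-yl)heptane-1,7-diol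
Product: 20 (2R,6R)-2,6-di(prop-2-en-1-yl)heptane-1,7-diyl diacetate
Conditions: Ac2O, pyridine, DMAP (cat.), CH2Cl2, 0 °C to rt
Reagents that add atoms: acetic anhydride, CC(=O)OC(C)=O
Why: DMAP-catalysed acylation of both primary alcohols should install the two acetates of the target at a point where only terminal alkenes remain as other functionality.

Step 10
Reactants: 20 (2R,6R)-2,6-di(prop-2-en-1-yl)heptane-1,7-diyl diacetate
Product: 22 (2R,6R)-2-(3-hydroxypropyl)-6-(prop-2-en-1-yl)heptane-1,7-diyl diacetate, via alkylborane 21 (not isolated)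
Conditions: 9-BBN (0.8 equiv), THF, 0 °C to rt; then NaBO3·4H2O, H2O, rt
Reagents that add atoms: sodium perborate tetrahydrate (oxygen source), O[B-]1(O)OO[B-](O)(O)OO1.[Na+].[Na+]
Why: 9-BBN adds anti-Markovnikov to a terminal alkene and, used in deficiency, should convert one allyl group into alkylborane 21, which near-neutral perborate oxidation turns into the primary alcohol without cleaving the acetates (hydroboration–oxidation); because the two arms are homotopic the mono-adduct is a single compound, and unreacted 20 is recovered for recycling.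

Step 11
Reactants: 22 (2R,6R)-2-(3-hydroxypropyl)-6-(prop-2-en-1-yl)heptane-1,7-diyl diacetate
Product: 23 (2R,6R)-2-(3-iodopropyl)-6-(prop-2-en-1-yl)heptane-1,7-diyl diacetate
Conditions: I2, PPh3, imidazole, CH2Cl2, 0 °C to rt
Reagents that add atoms: iodine, II
Why: Activation of the primary hydroxyl by the PPh3/I2/imidazole reagent and SN2 displacement by iodide (Garegg–Samuelsson iodination) should give the iodide under neutral conditions that the acetates tolerate.

Step 12
Reactants: 23 (2R,6R)-2-(3-iodopropyl)-6-(prop-2-en-1-yl)heptane-1,7-diyl diacetate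
Product: 24 [(4R,8R)-4,8-bis(acetoxymethyl)undec-10-en-1-yl]triphenylphosphonium iodide
Conditions: PPh3, MeCN, 80 °C
Reagents that add atoms: triphenylphosphine, c1ccc(cc1)P(c1ccccc1)c1ccccc1
Why: SN2 quaternisation of triphenylphosphine by the primary iodide should give the Wittig salt with C14 as the future ylide carbon.

Step 13
Reactants: 24 [(4R,8R)-4,8-bis(acetoxymethyl)undec-10-en-1-yl]triphenylphosphonium iodide, 25 1-{[tert-butyl(dimethyl)silyl]oxy}propan-2-one
Product: 27 (2R,6R)-2-[(3Z)-5-{[tert-butyl(dimethyl)silyl]oxy}-4-methylpent-3-en-1-yl]-6-(prop-2-en-1-yl)heptane-1,7-diyl diacetate, via phosphorus ylide 26 (not isolated)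
Conditions: NaN(SiMe3)2 (1.0 equiv), THF, −78 °C; then 25, −78 to 0 °C
Reagents that add atoms: 1-{[tert-butyl(dimethyl)silyl]oxy}propan-2-one (25), CC(=O)CO[Si](C)(C)C(C)(C)C
Why: One equivalent of NaN(SiMe3)2 should convert the salt into non-stabilised ylide 26 at −78 °C, where it adds to the activated α-silyloxy ketone faster than to an acetate, and the kinetically controlled cycloaddition places the ylide alkyl chain and the CH2OSi group on the same side, so that loss of Ph3PO gives the Z-trisubstituted allylic ether (Z-selective Wittig olefination of α-alkoxy ketones).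

Step 14
Reactants: 27 Z-allylic silyl ether diacetate with one allyl arm, 28 ethyl 4-hydroxybut-2-ynoate
Product: 30 3-[(2E,4R,8R,11Z)-4,8-bis(acetoxymethyl)-13-{[tert-butyl(dimethyl)silyl]oxy}-12-methyltrideca-2,11-dien-1-yl]furan-2(5H)-one, via hydroxy enoate 29 (not isolated)
Conditions: 28 (1.3 equiv), RuCl(C5H5)(C8H12) [CpRu(cod)Cl] (5 mol %), MeOH, 65 °C
Reagents that add atoms: ethyl 4-hydroxybut-2-ynoate (28), CCOC(=O)C#CCO
Why: The CpRu catalyst should join the terminal alkene carbon C4 to the alkyne carbon α to the ester and shift the alkene to C5=C6 by transfer of a C6 hydrogen (ruthenium-catalysed Alder-ene reaction of terminal alkenes with γ-hydroxy alkynoates), giving Z-hydroxy enoate 29, which lactonises in hot methanol to the α-substituted butenolide while the trisubstituted alkene, silyl ether and acetates are spectators.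

Step 15
Reactants: 30 butenolide with the C5=C6 alkene
Product: 31 3-[(4R,8R,11Z)-4,8-bis(acetoxymethyl)-13-{[tert-butyl(dimethyl)silyl]oxy}-12-methyltridec-11-en-1-yl]furan-2(5H)-one
Conditions: H2 (1 atm), RhCl(PPh3)3 (cat.), benzene/EtOH, rt
Reagents that add atoms: none
Why: RhCl(PPh3)3 hydrogenates 1,2-disubstituted alkenes much faster than trisubstituted or conjugated trisubstituted ones (chemoselective homogeneous hydrogenation), so only C5=C6 should be saturated.

Step 16
Reactants: 31 silyl-protected target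
Product: 32 3-[(4R,8R,11Z)-4,8-bis(acetoxymethyl)-13-hydroxy-12-methyltridec-11-en-1-yl]furan-2(5H)-one (CNP0139404.2)
Conditions: HF·pyridine, pyridine, THF, 0 °C to rt
Reagents that add atoms: none
Why: Buffered fluoride should cleave the primary allylic silyl ether (desilylation) while the acetates and the base-sensitive butenolide are left untouched, giving the target.

Compound list
1 | (R)-but-3-yn-2-ol | C[C@@H](O)C#C | starting material
2 | (R)-tert-butyl(but-3-yn-2-yloxy)dimethylsilane | C[C@@H](O[Si](C)(C)C(C)(C)C)C#C | intermediate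
3 | 1,3-dibromopropane | BrCCCBr | starting material
4 | lithium (3R)-3-{[tert-butyl(dimethyl)silyl]oxy}but-1-yn-1-ide (in situ) | [Li]C#C[C@@H](C)O[Si](C)(C)C(C)(C)C | intermediate
5 | (R)-[(7-bromohept-3-yn-2-yl)oxy](tert-butyl)dimethylsilane (in situ) | C[C@@H](O[Si](C)(C)C(C)(C)C)C#CCCCBr | intermediate
6 | (2R,10R)-2,10-bis{[tert-butyl(dimethyl)silyl]oxy}undeca-3,8-diyne | C[C@@H](O[Si](C)(C)C(C)(C)C)C#CCCCC#C[C@@H](C)O[Si](C)(C)C(C)(C)C | intermediate
7 | (2R,10R)-undeca-3,8-diyne-2,10-diol | C[C@@H](O)C#CCCCC#C[C@@H](C)O | intermediate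
8 | dilithium bis(cyclic alkenylalanate) of 7: each alkyne hydroaluminated anti, each AlH2 bonded to C4 (C8) and to the neighbouring alkoxide oxygen in a five-membered ring (in situ) | [Li+].[Li+].C[C@H]1O[AlH2-]C(=C1)CCCC1=C[C@@H](C)O[AlH2-]1 | intermediate
9 | (2R,3E,8E,10R)-undeca-3,8-diene-2,10-diol | C[C@@H](O)/C=C/CCC/C=C/[C@@H](C)O | intermediate
10 | triethyl orthoacetate | CCOC(C)(OCC)OCC | starting material
11 | (2R,3E,8E,10R)-2,10-bis(1,1-diethoxyethoxy)undeca-3,8-diene (in situ) | CCOC(C)(OCC)O[C@H](C)/C=C/CCC/C=C/[C@@H](C)OC(C)(OCC)OCC | intermediate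
12 | (2R,3E,8E,10R)-2,10-bis[(1-ethoxyethenyl)oxy]undeca-3,8-diene (in situ) | C=C(OCC)O[C@H](C)/C=C/CCC/C=C/[C@@H](C)OC(=C)OCC | intermediate
13 | diethyl (3R,7R)-3,7-di[(E)-prop-1-en-1-yl]nonanedioate | C/C=C/[C@@H](CC(=O)OCC)CCC[C@H](CC(=O)OCC)/C=C/C | intermediate
14 | diethyl (3R,7R)-3,7-bis(5-methyl-1,2,4-trioxolan-3-yl)nonanedioate (in situ; ozonide ring centres undefined) | CC1OC(OO1)[C@@H](CC(=O)OCC)CCC[C@H](CC(=O)OCC)C1OC(C)OO1 | intermediate
15 | diethyl (3R,7R)-3,7-bis(hydroxymethyl)nonanedioate (in situ) | OC[C@@H](CC(=O)OCC)CCC[C@H](CC(=O)OCC)CO | intermediate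
16 | (4R,4'R)-4,4'-(propane-1,3-diyl)bis(dihydrofuran-2(3H)-one) | O=C1OC[C@@H](C1)CCC[C@H](CC(=O)O2)C2 | intermediate
17 | (4R,4'R)-4,4'-(propane-1,3-diyl)bis(tetrahydrofuran-2-ol) (anomer mixture) | OC1OC[C@@H](C1)CCC[C@H](CC(O)O2)C2 | intermediate
18 | (3R,7R)-3,7-bis(hydroxymethyl)nonanedial (in situ, as its alkoxide) | OC[C@@H](CC=O)CCC[C@H](CC=O)CO | intermediate
19 | (2R,6R)-2,6-di(prop-2-en-1-yl)heptane-1,7-diol | OC[C@@H](CC=C)CCC[C@H](CC=C)CO | intermediate
20 | (2R,6R)-2,6-di(prop-2-en-1-yl)heptane-1,7-diyl diacetate | CC(=O)OC[C@@H](CC=C)CCC[C@H](CC=C)COC(C)=O | intermediate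
21 | (2S,6R)-2-[3-(9-borabicyclo[3.3.1]nonan-9-yl)propyl]-6-(prop-2-en-1-yl)heptane-1,7-diyl diacetate (in situ) | CC(=O)OC[C@@H](CC=C)CCC[C@H](CCCB1C2CCCC1CCC2)COC(C)=O | intermediate
22 | (2R,6R)-2-(3-hydroxypropyl)-6-(prop-2-en-1-yl)heptane-1,7-diyl diacetate | CC(=O)OC[C@@H](CC=C)CCC[C@H](CCCO)COC(C)=O | intermediate
23 | (2R,6R)-2-(3-iodopropyl)-6-(prop-2-en-1-yl)heptane-1,7-diyl diacetate | CC(=O)OC[C@@H](CC=C)CCC[C@H](CCCI)COC(C)=O | intermediate
24 | [(4R,8R)-4,8-bis(acetoxymethyl)undec-10-en-1-yl]triphenylphosphonium iodide | CC(=O)OC[C@@H](CC=C)CCC[C@H](CCC[P+](c1ccccc1)(c1ccccc1)c1ccccc1)COC(C)=O.[I-] | intermediate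
25 | 1-{[tert-butyl(dimethyl)silyl]oxy}propan-2-one | CC(=O)CO[Si](C)(C)C(C)(C)C | starting material
26 | [(4R,8R)-4,8-bis(acetoxymethyl)undec-10-en-1-ylidene]triphenylphosphorane (in situ) | CC(=O)OC[C@@H](CC=C)CCC[C@H](CCC=P(c1ccccc1)(c1ccccc1)c1ccccc1)COC(C)=O | intermediate
27 | (2R,6R)-2-[(3Z)-5-{[tert-butyl(dimethyl)silyl]oxy}-4-methylpent-3-en-1-yl]-6-(prop-2-en-1-yl)heptane-1,7-diyl diacetate | CC(=O)OC[C@@H](CC=C)CCC[C@H](CC/C=C(/C)CO[Si](C)(C)C(C)(C)C)COC(C)=O | intermediate
28 | ethyl 4-hydroxybut-2-ynoate | CCOC(=O)C#CCO | starting material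
29 | ethyl (2Z)-2-[(2E,4R,8R,11Z)-4,8-bis(acetoxymethyl)-13-{[tert-butyl(dimethyl)silyl]oxy}-12-methyltrideca-2,11-dien-1-yl]-4-hydroxybut-2-enoate (in situ) | CCOC(=O)/C(C/C=C/[C@H](COC(C)=O)CCC[C@H](CC/C=C(/C)CO[Si](C)(C)C(C)(C)C)COC(C)=O)=C\CO | intermediate
30 | 3-[(2E,4R,8R,11Z)-4,8-bis(acetoxymethyl)-13-{[tert-butyl(dimethyl)silyl]oxy}-12-methyltrideca-2,11-dien-1-yl]furan-2(5H)-one | O=C1OCC=C1C/C=C/[C@H](COC(C)=O)CCC[C@H](CC/C=C(/C)CO[Si](C)(C)C(C)(C)C)COC(C)=O | intermediate
31 | 3-[(4R,8R,11Z)-4,8-bis(acetoxymethyl)-13-{[tert-butyl(dimethyl)silyl]oxy}-12-methyltridec-11-en-1-yl]furan-2(5H)-one | CC(=O)OC[C@@H](CCCC1=CCOC1=O)CCC[C@H](CC/C=C(/C)CO[Si](C)(C)C(C)(C)C)COC(C)=O | intermediate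
32 | 3-[(4R,8R,11Z)-4,8-bis(acetoxymethyl)-13-hydroxy-12-methyltridec-11-en-1-yl]furan-2(5H)-one (CNP0139404.2) | CC(=O)OC[C@@H](CCCC1=CCOC1=O)CCC[C@H](CC/C=C(/C)CO)COC(C)=O | target

Total step count: 16.
Longest linear sequence: 16 steps (1 to 32); 3, 10, 25 and 28 are bought and enter directly.

Steps most likely to fail

Step 13. The ylide may transfer an acetyl group from one of the acetates to its own carbon instead of adding to the ketone, and the cycloaddition may lose its cis preference, eroding the Z geometry at C14=C15. The fallback sets out from diol 19, returns at 27, and moves the geometry-defining event to a Horner–Wadsworth–Emmons reaction run before the acetates exist.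
- Protection of 19 (NaH, PMBCl, Bu4NI, DMF) should give (2R,6R)-1,7-bis[(4-methoxybenzyl)oxy]-2,6-di(prop-2-en-1-yl)heptane F1.
- Hydroboration of one arm with a deficiency of 9-BBN should give 9-[(4S,8R)-4,8-bis{[(4-methoxybenzyl)oxy]methyl}undec-10-en-1-yl]-9-borabicyclo[3.3.1]nonane F2, oxidised with NaOH/H2O2 to (4R,8R)-4,8-bis{[(4-methoxybenzyl)oxy]methyl}undec-10-en-1-ol F3.
- Dess–Martin oxidation should give (4R,8R)-4,8-bis{[(4-methoxybenzyl)oxy]methyl}undec-10-enal F4.
- Still–Gennari olefination with methyl 2-[bis(2,2,2-trifluoroethoxy)phosphoryl]propanoate (KN(SiMe3)2, 18-crown-6, THF, −78 °C) should give methyl (2Z,6R,10R)-6,10-bis{[(4-methoxybenzyl)oxy]methyl}-2-methyltrideca-2,12-dienoate F5.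
- Reduction with i-Bu2AlH should give (2Z,6R,10R)-6,10-bis{[(4-methoxybenzyl)oxy]methyl}-2-methyltrideca-2,12-dien-1-ol F6.
- Silylation (TBSCl, imidazole) should give tert-butyl{[(2Z,6R,10R)-6,10-bis{[(4-methoxybenzyl)oxy]methyl}-2-methyltrideca-2,12-dien-1-yl]oxy}dimethylsilane F7.
- DDQ in wet CH2Cl2 should release (2R,6R)-2-[(3Z)-5-{[tert-butyl(dimethyl)silyl]oxy}-4-methylpent-3-en-1-yl]-6-(prop-2-en-1-yl)heptane-1,7-diol F8, and acetylation (Ac2O, pyridine, DMAP) gives 27.

Step 14. The alkene may couple at the alkyne carbon remote from the ester, the catalyst may move the terminal double bond along the chain before coupling, or the catalyst may stall on the 1,4-diene product. The fallback sets out from 27, returns at 31 and so also bypasses step 15; it builds the butenolide by enolate alkylation and sulfoxide elimination.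
- 9-BBN should add only to the terminal alkene of 27 to give (2S,6R)-2-[3-(9-borabicyclo[3.3.1]nonan-9-yl)propyl]-6-[(3Z)-5-{[tert-butyl(dimethyl)silyl]oxy}-4-methylpent-3-en-1-yl]heptane-1,7-diyl diacetate F9, oxidised with NaBO3·4H2O to (2R,6R)-2-[(3Z)-5-{[tert-butyl(dimethyl)silyl]oxy}-4-methylpent-3-en-1-yl]-6-(3-hydroxypropyl)heptane-1,7-diyl diacetate F10.
- I2/PPh3/imidazole should give (2R,6R)-2-[(3Z)-5-{[tert-butyl(dimethyl)silyl]oxy}-4-methylpent-3-en-1-yl]-6-(3-iodopropyl)heptane-1,7-diyl diacetate F11.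
- 3-(Phenylsulfanyl)dihydrofuran-2(3H)-one F12, made from commercial α-bromo-γ-butyrolactone, thiophenol and Et3N, is deprotonated with KN(SiMe3)2 (THF, −78 °C) to potassium 3-(phenylsulfanyl)-4,5-dihydrofuran-2-olate F13.
- Alkylation of F13 with F11 in THF/DMPU should give 3-[(4R,8R,11Z)-4,8-bis(acetoxymethyl)-13-{[tert-butyl(dimethyl)silyl]oxy}-12-methyltridec-11-en-1-yl]-3-(phenylsulfanyl)dihydrofuran-2(3H)-one F14.
- NaIO4 in MeOH/H2O should oxidise only sulfur to give 3-[(4R,8R,11Z)-4,8-bis(acetoxymethyl)-13-{[tert-butyl(dimethyl)silyl]oxy}-12-methyltridec-11-en-1-yl]-3-(phenylsulfinyl)dihydrofuran-2(3H)-one F15.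
- Thermal syn-elimination (toluene, 110 °C, CaCO3) toward the ring CH2 should give 31.

Step 2. After the first substitution the remaining primary bromide may lose HBr to the basic acetylide, or the second substitution may stall, leaving mono-alkylated and enyne material. The fallback sets out from 2, returns at 6, and builds the three-carbon bridge stepwise.
- Lithium acetylide 4 (from 2 and n-BuLi) should open oxetane under BF3·OEt2 activation (THF, −78 °C) to give (6R)-6-{[tert-butyl(dimethyl)silyl]oxy}hept-4-yn-1-ol F16.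
- I2/PPh3/imidazole should give (R)-tert-butyl[(7-iodohept-3-yn-2-yl)oxy]dimethylsilane F17.
- A second portion of 4 in THF/DMPU should displace the iodide to give 6.

Further compounds
F1 | step 13 | (2R,6R)-1,7-bis[(4-methoxybenzyl)oxy]-2,6-di(prop-2-en-1-yl)heptane | COc1ccc(COC[C@@H](CC=C)CCC[C@H](CC=C)COCc2ccc(OC)cc2)cc1
F2 | step 13 | 9-[(4S,8R)-4,8-bis{[(4-methoxybenzyl)oxy]methyl}undec-10-en-1-yl]-9-borabicyclo[3.3.1]nonane | COc1ccc(COC[C@@H](CC=C)CCC[C@H](CCCB2C3CCCC2CCC3)COCc2ccc(OC)cc2)cc1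
F3 | step 13 | (4R,8R)-4,8-bis{[(4-methoxybenzyl)oxy]methyl}undec-10-en-1-ol | COc1ccc(COC[C@@H](CC=C)CCC[C@H](CCCO)COCc2ccc(OC)cc2)cc1
F4 | step 13 | (4R,8R)-4,8-bis{[(4-methoxybenzyl)oxy]methyl}undec-10-enal | COc1ccc(COC[C@@H](CC=C)CCC[C@H](CCC=O)COCc2ccc(OC)cc2)cc1
F5 | step 13 | methyl (2Z,6R,10R)-6,10-bis{[(4-methoxybenzyl)oxy]methyl}-2-methyltrideca-2,12-dienoate | COc1ccc(COC[C@@H](CC=C)CCC[C@H](CC/C=C(/C)C(=O)OC)COCc2ccc(OC)cc2)cc1
F6 | step 13 | (2Z,6R,10R)-6,10-bis{[(4-methoxybenzyl)oxy]methyl}-2-methyltrideca-2,12-dien-1-ol | COc1ccc(COC[C@@H](CC=C)CCC[C@H](CC/C=C(/C)CO)COCc2ccc(OC)cc2)cc1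
F7 | step 13 | tert-butyl{[(2Z,6R,10R)-6,10-bis{[(4-methoxybenzyl)oxy]methyl}-2-methyltrideca-2,12-dien-1-yl]oxy}dimethylsilane | COc1ccc(COC[C@@H](CC=C)CCC[C@H](CC/C=C(/C)CO[Si](C)(C)C(C)(C)C)COCc2ccc(OC)cc2)cc1
F8 | step 13 | (2R,6R)-2-[(3Z)-5-{[tert-butyl(dimethyl)silyl]oxy}-4-methylpent-3-en-1-yl]-6-(prop-2-en-1-yl)heptane-1,7-diol | OC[C@@H](CC=C)CCC[C@H](CC/C=C(/C)CO[Si](C)(C)C(C)(C)C)CO
F9 | step 14 | (2S,6R)-2-[3-(9-borabicyclo[3.3.1]nonan-9-yl)propyl]-6-[(3Z)-5-{[tert-butyl(dimethyl)silyl]oxy}-4-methylpent-3-en-1-yl]heptane-1,7-diyl diacetate | CC(=O)OC[C@@H](CCCB1C2CCCC1CCC2)CCC[C@H](CC/C=C(/C)CO[Si](C)(C)C(C)(C)C)COC(C)=O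
F10 | step 14 | (2R,6R)-2-[(3Z)-5-{[tert-butyl(dimethyl)silyl]oxy}-4-methylpent-3-en-1-yl]-6-(3-hydroxypropyl)heptane-1,7-diyl diacetate | CC(=O)OC[C@@H](CCCO)CCC[C@H](CC/C=C(/C)CO[Si](C)(C)C(C)(C)C)COC(C)=O
F11 | step 14 | (2R,6R)-2-[(3Z)-5-{[tert-butyl(dimethyl)silyl]oxy}-4-methylpent-3-en-1-yl]-6-(3-iodopropyl)heptane-1,7-diyl diacetate | CC(=O)OC[C@@H](CCCI)CCC[C@H](CC/C=C(/C)CO[Si](C)(C)C(C)(C)C)COC(C)=O
F12 | step 14 | 3-(phenylsulfanyl)dihydrofuran-2(3H)-one (racemic) | O=C1OCCC1Sc1ccccc1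
F13 | step 14 | potassium 3-(phenylsulfanyl)-4,5-dihydrofuran-2-olate | [K+].[O-]C1=C(Sc2ccccc2)CCO1
F14 | step 14 | 3-[(4R,8R,11Z)-4,8-bis(acetoxymethyl)-13-{[tert-butyl(dimethyl)silyl]oxy}-12-methyltridec-11-en-1-yl]-3-(phenylsulfanyl)dihydrofuran-2(3H)-one (both epimers at the lactone α-carbon) | CC(=O)OC[C@@H](CCCC1(Sc2ccccc2)CCOC1=O)CCC[C@H](CC/C=C(/C)CO[Si](C)(C)C(C)(C)C)COC(C)=O
F15 | step 14 | 3-[(4R,8R,11Z)-4,8-bis(acetoxymethyl)-13-{[tert-butyl(dimethyl)silyl]oxy}-12-methyltridec-11-en-1-yl]-3-(phenylsulfinyl)dihydrofuran-2(3H)-one (diastereomer mixture) | CC(=O)OC[C@@H](CCCC1(S(=O)c2ccccc2)CCOC1=O)CCC[C@H](CC/C=C(/C)CO[Si](C)(C)C(C)(C)C)COC(C)=O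
F16 | step 2 | (6R)-6-{[tert-butyl(dimethyl)silyl]oxy}hept-4-yn-1-ol | C[C@@H](O[Si](C)(C)C(C)(C)C)C#CCCCO
F17 | step 2 | (R)-tert-butyl[(7-iodohept-3-yn-2-yl)oxy]dimethylsilane | C[C@@H](O[Si](C)(C)C(C)(C)C)C#CCCCI
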